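# Total synthesis proposal for CNP0310968.1: daucane 6-O-(E)-p-coumarate by a gold-catalysed (4+3) folding of an acyclic allene–diene

## Analysis of the target

- **Skeleton.** The target is the 6-O-(E)-p-coumarate of a daucane sesquiterpene. Ring A is the cyclopentane C1–C5. Ring B is the cycloheptenone C1, C5–C10. The rings share the C1–C5 bond.
- **Numbering.** Daucane numbering is used throughout: C15 is the methyl on C1, C14 the methyl on C8, and C11–C13 the isopropyl on C4. β is the face that carries C15.
- **Stereocentres.** Four contiguous centres must be set: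
  - C1 (R): quaternary, methyl β.
  - C5 (S): H α.
  - C4 (R): tertiary OH β, isopropyl α.
  - C6 (S): acyloxy α.
- **Relations.** The ring fusion is trans, O4 and C6 are cis on ring A, and O6 is cis to H5.
- **Sensitive groups.**
  - The γ-acyloxy enone C6–C9 can eliminate vinylogously.
  - The tertiary carbinol C4 can dehydrate, or undergo retro-aldol cleavage once C6 is a ketone.
  - The cinnamate and the free phenol also need care.
- **What is hard.** The difficulty is the trans C1–C5 bond between a quaternary and a tertiary carbon.
  - A chain on C1 or C5 of a preformed ring B can only reach its own face.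
  - A cycloaddition onto a cyclopentene adds both bonds to one face.
  - Both therefore give the cis fusion.
- **The feature that invites the key move.** Ring B divides into two units.
  - The three-carbon unit C9–C10–C1 has oxygenated C9 at one end and quaternary C1 at the other.
  - The four-carbon unit is C5–C6–C7–C8.
  - The two units are already joined by the three ring A atoms C2–C3–C4.
  - This is the pattern of an intramolecular (4+3) cycloaddition of an allyl cation and a diene across C1–C5 and C8–C9.

## Retrosynthetic reasoning

**C6–O acyl bond.** The ester is the most labile bond and is made last: 23 comes from 22 by loss of two silyl groups. 22 comes from alcohol 18 and the protected acid 21, which is made from 19. The tertiary O4 stays silylated, so only the secondary C6–OH can be acylated.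

**C6–O bond.** The γ-hydroxy enone of 18 is read as a C6/C9 1,4-dioxygenated unit. It therefore comes from the cyclic diene C6=C7–C8=C9 of silyl dienol ether 15 by photooxygenation. 15 comes from enone 14. As a result, no oxygen at C6 has to pass through the cationic key step. The forward reaction must add oxygen to the α face, which is the face of H5 and lies opposite the C5–C4 bond.

**C9 carbonyl.** Enone 14 is the hydrolysed and conjugated form of enol acetate 13. The position of the C6=C7 bond in 13 does not matter, because both ketone isomers give the same dienol ether 15.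

**C1–C5 and C8–C9 (key disconnection).** Cutting these two bonds of 13 opens both rings at once and leads to the acyclic allenyl acetate–diene 12.
- They are cut here because the pair contains the hardest bond of the target.
- The relative configuration at C1 and C5 then follows from alkene geometry and transition-state topology rather than from ring strain.
- The precursor keeps a single stereocentre, C4.
- The forward reaction must form both bonds suprafacially, give the trans fusion, and place the oxygen on C9.

**Allene.** 12 is the 3,3-shifted isomer of the tertiary propargylic acetate 11, the silyl ether of 10. The carbinol carbon that becomes C1 is planarised later, so its configuration need not be controlled.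

**C4–C5 bond.** Carbinol 10 comes from ketone 6 and a dienyl metal made from enyne 7. This is the only step in which a catalyst sets a stereocentre; C1, C5 and C6 are relayed from it.

**C1–C10 and C3–C4 bonds.** 6 comes from diketone 3 and the acetylide 4, using the difference between a methyl and an isopropyl ketone. 3 comes from 1 and 2 by acyl-anion conjugate addition.

## Alternatives that were turned down

**Alternative 1:** the textbook route.
- *Disconnection:* C7=C8 by ring-closing metathesis, after ring A has been dressed stepwise.
- *Forward key step:*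
  1. Asymmetric conjugate addition to a commercial β-methylcyclopentenone.
  2. Aldol trapping at C5.
  3. Isopropyl addition at C4.
  4. Closure of the triene diol A1 with second-generation Grubbs catalyst.
- *Why turned down:*
  - The C1/C5 relation rests only on the small size difference between a methyl and a CH2 group on the same quaternary carbon.
  - C5 remains epimerisable next to the C4 ketone.
  - The β-hydroxy ketone must survive a basic isopropyl organometallic, with retro-aldol and enolisation as risks.
  - Each stereocentre costs its own operation plus protecting-group steps.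
  - The ring closure itself sets no stereocentre.

**Alternative 2:** oxidopyrylium (5+2) cycloaddition.
- *Disconnection:* C1–C10 and C5–C6.
- *Forward key step:* a methyl-substituted 3-oxidopyrylium ylide adds to a β-methylcyclopentenone to give the oxa-bridged tricycle A2. SmI2 then cleaves the C10–O bond and would unveil exactly the C6–OH/C7=C8/C9=O array.
- *Why turned down:*
  - Suprafacial addition to a cyclic alkene puts C15 and H5 on the same face, which is the cis fusion.
  - Correction at C5 would have to pass through an enolate that is β to the C6 oxygen, so elimination is likely.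
  - The ylide is planar and achiral, so the absolute configuration has no source.
  - The enone radical anion can also expel the C6–O bond vinylogously.

**Alternative 3:** aldol closure of ring A.
- *Disconnection:* C4–C5, the 1,3-dioxygen retron O4/O6.
- *Forward key step:* the monocyclic triketone A3 closes by intramolecular aldol addition, followed by hydroxyl-directed reduction at C6.
- *Why turned down:*
  - The chain on C1 can only reach C5 of the endocyclic enolate from its own face, so the kinetic product is cis-fused and has the wrong C1 relation to both C4 and C5.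
  - Rescue by retro-aldol equilibration has no clear thermodynamic bias between cis and trans angular-methyl hydroazulenones.
  - That equilibration also competes with dehydration.
  - The lone, remote stereocentre of A3 needs a multistep ring synthesis of its own.

Key step: step 6

**Remark on the chemistry:** the carbinol carbon C3 of 5, 6, 10 and 11 and the allene axis of 12 are carried as mixtures, because this carbon (C1 of the target) becomes planar in step 6. Their SMILES leave it undefined.

**Assumption:** (E)-pent-3-en-1-yne (7) is taken as a purchasable enyne.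

## Steps

Step 1
Reactants: 1 isobutyraldehyde; 2 methyl vinyl ketone
Product: 3 6-methylheptane-2,5-dione
Conditions: 3-benzyl-5-(2-hydroxyethyl)-4-methylthiazolium chloride (10 mol %), Et3N, EtOH, 80 °C
Reagents that add atoms: none
Why: Stetter reaction; the thiazolylidene turns the aldehyde into an acyl anion equivalent that adds 1,4 to the enone, a standard entry to 1,4-diketones from aliphatic aldehydes.

Step 2
Reactants: 3 6-methylheptane-2,5-dione; 4 ethynylmagnesium bromide
Product: 6 3,7-dimethyl-6-oxooct-1-yn-3-yl acetate (racemic), via bromomagnesium alkoxide 5 (not isolated)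
Conditions: 4 (1.0 equiv), THF, −78 °C; then Ac2O, DMAP (cat.), −78 °C to rt
Reagents that add atoms: acetic anhydride CC(=O)OC(C)=O
Why: Grignard 1,2-addition should take the unhindered methyl ketone before the α-branched isopropyl ketone, and acylating the alkoxide in the same flask prevents hemiketal formation with the remaining ketone. The new centre is not controlled and need not be.

Step 3
Reactants: 6 3,7-dimethyl-6-oxooct-1-yn-3-yl acetate (racemic); 7 (E)-pent-3-en-1-yne
Product: 10 (6R,7E,9E)-6-hydroxy-3-methyl-6-(propan-2-yl)undeca-7,9-dien-1-yn-3-yl acetate, via dienylzirconocene chloride 8 (not isolated), via dienyl(methyl)zinc 9 (not isolated)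
Conditions: 7, Cp2Zr(H)Cl, CH2Cl2, rt; Zn(CH3)2, toluene, −78 °C; then 6, Ti(OiPr)4 (1.2 equiv), trans-cyclohexane-1,2-diamine bis(2-hydroxycamphor-10-sulfonamide) ligand (10 mol %), rt; aq NH4Cl
Reagents that add atoms: none
Why: This is syn-hydrozirconation of the terminal alkyne, zirconium-to-zinc transmetalation and titanium-catalysed asymmetric dienylation of a ketone. The chiral titanium bis(sulfonamide) diolate differentiates the branched isopropyl group from the linear chain, and the ligand enantiomer is chosen to give 6R (C4 of the target). The organozinc leaves the acetate and the terminal alkyne untouched.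

Step 4
Reactants: 10 (6R,7E,9E)-6-hydroxy-3-methyl-6-(propan-2-yl)undeca-7,9-dien-1-yn-3-yl acetate
Product: 11 (6R,7E,9E)-3-methyl-6-(propan-2-yl)-6-(triethylsilyloxy)undeca-7,9-dien-1-yn-3-yl acetate
Conditions: TESOTf, 2,6-lutidine, CH2Cl2, −78 to 0 °C
Reagents that add atoms: triethylsilyl trifluoromethanesulfonate CC[Si](CC)(CC)OS(=O)(=O)C(F)(F)F
Why: Silylation with a silyl triflate and a hindered base works on crowded tertiary alcohols. It removes the hydroxyl nucleophile that would otherwise add to the activated allene in step 6.

Step 5
Reactants: 11 (6R,7E,9E)-3-methyl-6-(propan-2-yl)-6-(triethylsilyloxy)undeca-7,9-dien-1-yn-3-yl acetate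
Product: 12 (6R,7E,9E)-3-methyl-6-(propan-2-yl)-6-(triethylsilyloxy)undeca-1,2,7,9-tetraen-1-yl acetate (both allene epimers)
Conditions: AgSbF6 (5 mol %), CH2Cl2, rt, dark
Reagents that add atoms: none
Why: Saucy–Marbet type silver-catalysed 3,3-acyloxy shift of a tertiary propargylic acetate with a terminal alkyne, the classical route to 3,3-dialkylallenyl acetates. C4 is not touched.

Step 6
Reactants: 12 (6R,7E,9E)-3-methyl-6-(propan-2-yl)-6-(triethylsilyloxy)undeca-1,2,7,9-tetraen-1-yl acetate (both allene epimers)
Product: 13 4β-(triethylsilyloxy)-5αH,8αH-dauca-6,9-dien-9-yl acetate (trans-fused; C15 and C14 β)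
Conditions: chloro[1,3-bis(2,6-diisopropylphenyl)imidazol-2-ylidene]gold (5 mol %), AgSbF6 (5 mol %), CH2Cl2, 0 °C to rt
Reagents that add atoms: none
Why: The cationic gold complex binds the allene and turns C9–C10–C1 into a 2-auro-allyl cation, stabilised at C9 by the acetoxy group and at C1 by two alkyl groups; this unit adds in a concerted, asynchronous (4+3) cycloaddition to the s-cis diene C5–C8, forming C1–C5 and C8–C9, and the cycloheptenyl gold carbene at C10 collapses by 1,2-hydride shift from C9 (C1 has no hydrogen) to the enol acetate with release of the catalyst. The closest known reaction type is the gold- or platinum-catalysed intramolecular (4+3) cycloaddition of allenedienes with a three-atom tether, including acyloxyallenes derived from propargylic esters. Ring B closes by the cycloaddition itself, suprafacially on both partners, and ring A closes in the same event as the tether ring through the C1–C5 bond. The extended (exo-like) transition state, favoured because it keeps the ligated gold on C10 away from the diene, puts the tether outside and C15 inside on C1 (known substrates also carry one inside methyl group) and, together with the E-configured C5=C6 bond, places C15 anti to H5, which is the trans fusion; C8 follows from the E geometry of C7=C8 and is erased in step 7. The diene face is chosen by C4: C3 must point towards the cation, the isopropyl group takes the open position and the smaller silyloxy group accepts the allylic 1,3-contact with H6, which makes O4 cis to C6 as in the target. The step needs (4+3) with hydride shift rather than ring contraction to the (4+2) product, secured by the strongly donating carbene ligand and by the hydride on oxygen-bearing C9, and it needs trapping of the cation faster than proton loss, secured by the fully substituted C4 in the tether.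

Step 7
Reactants: 13 4β-(triethylsilyloxy)-5αH,8αH-dauca-6,9-dien-9-yl acetate
Product: 14 4β-(triethylsilyloxy)-5αH-dauc-7-en-9-one
Conditions: K2CO3 (0.2 equiv), MeOH, 0 °C to rt
Reagents that add atoms: none
Why: Methanolysis of the enol acetate gives the β,γ-unsaturated ketone. Its doubly activated H8 is exchanged under the same conditions, so the alkene moves into conjugation. C1, C4 and C5 are not acidic positions and are not touched.

Step 8
Reactants: 14 4β-(triethylsilyloxy)-5αH-dauc-7-en-9-one
Product: 15 9-(tert-butyldimethylsilyloxy)-4β-(triethylsilyloxy)-5αH-dauca-6,8-diene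
Conditions: TBSOTf, Et3N, CH2Cl2, 0 °C
Reagents that add atoms: tert-butyldimethylsilyl trifluoromethanesulfonate CC(C)(C)[Si](C)(C)OS(=O)(=O)C(F)(F)F
Why: Soft enolisation with a silyl triflate and an amine gives the linear (extended) dienol ether by loss of a γ-proton at C6. The alternative α′ position C10 is neopentyl and hindered, and any residual β,γ-isomer of 14 gives the same product.

Step 9
Reactants: 15 9-(tert-butyldimethylsilyloxy)-4β-(triethylsilyloxy)-5αH-dauca-6,8-diene
Product: 18 6α-hydroxy-4β-(triethylsilyloxy)-5αH-dauc-7-en-9-one, via 6α,9α-endoperoxide 16 (not isolated), via 6α-hydroperoxide 17 (not isolated)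
Conditions: O2, tetraphenylporphyrin (cat.), visible light, CH2Cl2, −78 °C; then MeOH, PPh3, −78 °C to rt
Reagents that add atoms: dioxygen O=O
Why: Singlet oxygen adds (4+2) across the cisoid ring diene at C6 and C9; methanol then opens the silyl peroxyketal to the γ-hydroperoxy enone and the phosphine reduces it. C6 is set by approach from the α face, where C5 carries only hydrogen, while the β face is blocked by the C5–C4 bond with its silyloxy group and by C15.

Step 10
Reactants: 19 p-coumaric acid
Product: 21 (E)-3-[4-(tert-butyldimethylsilyloxy)phenyl]prop-2-enoic acid, via bis-silylated coumarate 20 (not isolated)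
Conditions: TBSCl (2.2 equiv), imidazole, DMF, rt; then AcOH–THF–H2O, rt
Reagents that add atoms: tert-butyldimethylsilyl chloride CC(C)(C)[Si](C)(C)Cl
Why: Exhaustive silylation followed by selective hydrolysis of the much more labile silyl ester, a standard phenol protection of hydroxycinnamic acids. The E alkene is not affected.

Step 11
Reactants: 18 6α-hydroxy-4β-(triethylsilyloxy)-5αH-dauc-7-en-9-one; 21 (E)-3-[4-(tert-butyldimethylsilyloxy)phenyl]prop-2-enoic acid
Product: 22 4β-(triethylsilyloxy)-9-oxo-5αH-dauc-7-en-6α-yl (E)-3-[4-(tert-butyldimethylsilyloxy)phenyl]prop-2-enoate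
Conditions: DCC, DMAP, CH2Cl2, rt
Reagents that add atoms: none
Why: Steglich esterification acylates at oxygen, so C6 keeps its configuration. The only free hydroxyl group is the secondary one at C6.

Step 12
Reactants: 22 4β-(triethylsilyloxy)-9-oxo-5αH-dauc-7-en-6α-yl (E)-3-[4-(tert-butyldimethylsilyloxy)phenyl]prop-2-enoate
Product: 23 (3R,3aS,4S,8aR)-3-hydroxy-6,8a-dimethyl-7-oxo-3-(propan-2-yl)-1,2,3,3a,4,7,8,8a-octahydroazulen-4-yl (2E)-3-(4-hydroxyphenyl)prop-2-enoate (target)
Conditions: HF·pyridine, pyridine, THF, 0 °C to rt
Reagents that add atoms: none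
Why: Buffered fluoride-mediated desilylation removes the phenolic and the tertiary silyl ether in one operation. These mildly acidic conditions avoid ester cleavage, acyl migration and vinylogous elimination of the γ-acyloxy enone.

## Compound list

1 | isobutyraldehyde | CC(C)C=O | starting material
2 | methyl vinyl ketone | CC(=O)C=C | starting material
3 | 6-methylheptane-2,5-dione | CC(=O)CCC(=O)C(C)C | intermediate
4 | ethynylmagnesium bromide | C#C[Mg]Br | starting material
5 | bromomagnesium 3,7-dimethyl-6-oxooct-1-yn-3-olate | CC(C)C(=O)CCC(C)(O[Mg]Br)C#C | intermediate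
6 | 3,7-dimethyl-6-oxooct-1-yn-3-yl acetate (racemic) | CC(C)C(=O)CCC(C)(OC(C)=O)C#C | intermediate
7 | (E)-pent-3-en-1-yne | C/C=C/C#C | starting material
8 | chloro[(1E,3E)-penta-1,3-dienyl]zirconocene | C/C=C/C=C/[Zr](Cl)(C1C=CC=C1)C1C=CC=C1 | intermediate
9 | methyl[(1E,3E)-penta-1,3-dienyl]zinc | C/C=C/C=C/[Zn]C | intermediate
10 | (6R,7E,9E)-6-hydroxy-3-methyl-6-(propan-2-yl)undeca-7,9-dien-1-yn-3-yl acetate | C#CC(C)(OC(C)=O)CC[C@@](O)(C(C)C)/C=C/C=C/C | intermediate
11 | (6R,7E,9E)-3-methyl-6-(propan-2-yl)-6-(triethylsilyloxy)undeca-7,9-dien-1-yn-3-yl acetate | C#CC(C)(OC(C)=O)CC[C@@](O[Si](CC)(CC)CC)(C(C)C)/C=C/C=C/C | intermediate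
12 | (6R,7E,9E)-3-methyl-6-(propan-2-yl)-6-(triethylsilyloxy)undeca-1,2,7,9-tetraen-1-yl acetate | CC(=O)OC=C=C(C)CC[C@@](O[Si](CC)(CC)CC)(C(C)C)/C=C/C=C/C | intermediate
13 | 4β-(triethylsilyloxy)-5αH,8αH-dauca-6,9-dien-9-yl acetate | C[C@H]1C=C[C@@H]2[C@](C)(CC[C@@]2(O[Si](CC)(CC)CC)C(C)C)C=C1OC(C)=O | intermediate
14 | 4β-(triethylsilyloxy)-5αH-dauc-7-en-9-one | CC1=CC[C@@H]2[C@](C)(CC[C@@]2(O[Si](CC)(CC)CC)C(C)C)CC1=O | intermediate
15 | 9-(tert-butyldimethylsilyloxy)-4β-(triethylsilyloxy)-5αH-dauca-6,8-diene | CC=1C=C[C@@H]2[C@](C)(CC[C@@]2(O[Si](CC)(CC)CC)C(C)C)CC=1O[Si](C)(C)C(C)(C)C | intermediate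
16 | 9β-(tert-butyldimethylsilyloxy)-6α,9α-epidioxy-4β-(triethylsilyloxy)-5αH-dauc-7-ene | CC1=C[C@H]3[C@@H]2[C@](C)(CC[C@@]2(O[Si](CC)(CC)CC)C(C)C)C[C@]1(O[Si](C)(C)C(C)(C)C)OO3 | intermediate
17 | 6α-hydroperoxy-4β-(triethylsilyloxy)-5αH-dauc-7-en-9-one | CC1=C[C@H](OO)[C@@H]2[C@](C)(CC[C@@]2(O[Si](CC)(CC)CC)C(C)C)CC1=O | intermediate
18 | 6α-hydroxy-4β-(triethylsilyloxy)-5αH-dauc-7-en-9-one | CC1=C[C@H](O)[C@@H]2[C@](C)(CC[C@@]2(O[Si](CC)(CC)CC)C(C)C)CC1=O | intermediate
19 | p-coumaric acid | OC(=O)/C=C/c1ccc(O)cc1 | starting material
20 | tert-butyldimethylsilyl (E)-3-[4-(tert-butyldimethylsilyloxy)phenyl]prop-2-enoate | CC(C)(C)[Si](C)(C)OC(=O)/C=C/c1ccc(O[Si](C)(C)C(C)(C)C)cc1 | intermediate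
21 | (E)-3-[4-(tert-butyldimethylsilyloxy)phenyl]prop-2-enoic acid | OC(=O)/C=C/c1ccc(O[Si](C)(C)C(C)(C)C)cc1 | intermediate
22 | 4β-(triethylsilyloxy)-9-oxo-5αH-dauc-7-en-6α-yl (E)-3-[4-(tert-butyldimethylsilyloxy)phenyl]prop-2-enoate | CC1=C[C@H](OC(=O)/C=C/c2ccc(O[Si](C)(C)C(C)(C)C)cc2)[C@@H]2[C@](C)(CC[C@@]2(O[Si](CC)(CC)CC)C(C)C)CC1=O | intermediate
23 | (3R,3aS,4S,8aR)-3-hydroxy-6,8a-dimethyl-7-oxo-3-(propan-2-yl)-1,2,3,3a,4,7,8,8a-octahydroazulen-4-yl (2E)-3-(4-hydroxyphenyl)prop-2-enoate | CC1=C[C@H](OC(=O)/C=C/c2ccc(O)cc2)[C@@H]2[C@](C)(CC[C@@]2(O)C(C)C)CC1=O | target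

## Step count and least certain steps

Total step count: 12. Longest linear sequence: 11 (steps 1–9, 11, 12).

**Step 6 (key step).**
- *What may go wrong:*
  - The allyl cation may lose a proton from C15 or C2 to give a conjugated dienyl acetate.
  - The acetate may shuttle back to the propargylic ester and on to a 1,2-shifted vinyl carbenoid, which would put the oxygen on C10.
  - The carbene at C10 may collapse by acyloxy or alkyl shift instead of hydride shift; the alkyl shift gives the ring-contracted (4+2) product.
  - The silyl ether oxygen may attack C1.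
  - All of these arise because the cation is long-lived and the acyl group can participate.
- *Fallback:* it sets out from 12 and returns at 14, and it changes the cation precursor so that acyl participation is structurally impossible.
  - Cleavage of the enol ester with methyllithium, then O-silylation of the allenolate with triisopropylsilyl triflate, would give the siloxyallene F1.
  - Cycloaddition of F1 with PtCl2 in toluene, or with the same gold complex, would give the triisopropylsilyl enol ether F2, whose carbene precursor can only collapse by hydride shift.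
  - Buffered fluoride at low temperature would give 14.

**Step 3.**
- *What may go wrong:* the α-branched ketone may react slowly, so that methyl transfer from zinc competes. Face discrimination between an isopropyl and a primary alkyl group may also be incomplete.
- *Fallback:* it sets out from 1 and 9 and returns at 11. It moves the asymmetric event to an aldehyde addition and then builds the tertiary centre by a stereospecific 1,2-metallate shift.
  - Amino-alcohol-catalysed addition of 9 to 1 (3-exo-morpholinoisoborneol, enantiomer chosen for 3R) would give the secondary dienol F3.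
  - Carbamoylation of F3 would give the N,N-diisopropylcarbamate F4.
  - Lithiation of F4 (s-BuLi, TMEDA, retention) is followed by trapping with the pinacol boronate F5, made from commercial 2-(2-bromoethyl)-2-methyl-1,3-dioxolane through its Grignard reagent.
  - Migration anti to the carbamate would then give the tertiary boronate F6.
  - Oxidation with retention would give the carbinol ketal F7.
  - Silylation would give the triethylsilyl ether F8.
  - Mild transketalisation would give the methyl ketone F9.
  - Addition of 4 to F9 with an acetic anhydride quench would give 11.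

**Step 9.**
- *What may go wrong:* an ene reaction at the C14 methyl group, or attack at the electron-rich C8=C9 bond, may compete with the (4+2) mode. Facial selectivity at C6 may be eroded by the α-isopropyl group.
- *Fallback:* it sets out from 14 and returns at 23. It replaces photooxygenation by C–H oxidation plus hydroxyl-directed reduction.
  - Allylic oxidation of 14 with dirhodium tetracaprolactamate and tert-butyl hydroperoxide would give the enedione F10.
  - HF·pyridine would free the hydroxy enedione F11.
  - Evans–Saksena reduction with Me4NBH(OAc)3, bound to the β-oriented O4, would deliver hydride to the β face of C6 only and give the diol F12.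
  - Steglich acylation of the secondary hydroxyl with 21 would give the ester F13.
  - Desilylation of F13 would give 23.

**Step 11.**
- *What may go wrong:* the C6 hydroxyl is flanked by C5 with two fully substituted neighbours. Acyl transfer may therefore be slower than rearrangement of the O-acylisourea to the N-acylurea.
- *Fallback:* it sets out from 18 and returns at 22, and it builds the cinnamate on the alcohol.
  - Acylation with the small diethylphosphonoacetic acid would give the phosphonoacetate F14.
  - A Horner–Wadsworth–Emmons reaction of F14 with commercial 4-(tert-butyldimethylsilyloxy)benzaldehyde (LiCl, DBU) would give 22 as the E isomer.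

## Further compounds

F1 | step 6 | (6R,7E,9E)-3-methyl-6-(propan-2-yl)-6-(triethylsilyloxy)-1-(triisopropylsilyloxy)undeca-1,2,7,9-tetraene | CC(C)[Si](OC=C=C(C)CC[C@@](O[Si](CC)(CC)CC)(C(C)C)/C=C/C=C/C)(C(C)C)C(C)C
F2 | step 6 | 4β-(triethylsilyloxy)-9-(triisopropylsilyloxy)-5αH,8αH-dauca-6,9-diene | C[C@H]1C=C[C@@H]2[C@](C)(CC[C@@]2(O[Si](CC)(CC)CC)C(C)C)C=C1O[Si](C(C)C)(C(C)C)C(C)C
F3 | step 3 | (3R,4E,6E)-2-methylocta-4,6-dien-3-ol | CC(C)[C@@H](O)/C=C/C=C/C
F4 | step 3 | (3R,4E,6E)-2-methylocta-4,6-dien-3-yl N,N-diisopropylcarbamate | CC(C)[C@@H](OC(=O)N(C(C)C)C(C)C)/C=C/C=C/C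
F5 | step 3 | 4,4,5,5-tetramethyl-2-[2-(2-methyl-1,3-dioxolan-2-yl)ethyl]-1,3,2-dioxaborolane | CC1(CCB2OC(C)(C)C(C)(C)O2)OCCO1
F6 | step 3 | tertiary dienyl pinacol boronate (boron in place of O4; ethylene ketal at C1) | CC1(CC[C@@](B2OC(C)(C)C(C)(C)O2)(C(C)C)/C=C/C=C/C)OCCO1
F7 | step 3 | (3R,4E,6E)-1-(2-methyl-1,3-dioxolan-2-yl)-3-(propan-2-yl)octa-4,6-dien-3-ol | CC1(CC[C@@](O)(C(C)C)/C=C/C=C/C)OCCO1
F8 | step 3 | triethylsilyl ether of F7 | CC1(CC[C@@](O[Si](CC)(CC)CC)(C(C)C)/C=C/C=C/C)OCCO1
F9 | step 3 | (5R,6E,8E)-5-(propan-2-yl)-5-(triethylsilyloxy)deca-6,8-dien-2-one | CC(=O)CC[C@@](O[Si](CC)(CC)CC)(C(C)C)/C=C/C=C/C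
F10 | step 9 | 4β-(triethylsilyloxy)-5αH-dauc-7-ene-6,9-dione | CC1=CC(=O)[C@@H]2[C@](C)(CC[C@@]2(O[Si](CC)(CC)CC)C(C)C)CC1=O
F11 | step 9 | 4β-hydroxy-5αH-dauc-7-ene-6,9-dione | CC1=CC(=O)[C@@H]2[C@](C)(CC[C@@]2(O)C(C)C)CC1=O
F12 | step 9 | 4β,6α-dihydroxy-5αH-dauc-7-en-9-one | CC1=C[C@H](O)[C@@H]2[C@](C)(CC[C@@]2(O)C(C)C)CC1=O
F13 | step 9 | 4β-hydroxy-9-oxo-5αH-dauc-7-en-6α-yl (E)-3-[4-(tert-butyldimethylsilyloxy)phenyl]prop-2-enoate | CC1=C[C@H](OC(=O)/C=C/c2ccc(O[Si](C)(C)C(C)(C)C)cc2)[C@@H]2[C@](C)(CC[C@@]2(O)C(C)C)CC1=O
F14 | step 11 | 4β-(triethylsilyloxy)-9-oxo-5αH-dauc-7-en-6α-yl 2-(diethoxyphosphoryl)acetate | CC1=C[C@H](OC(=O)CP(=O)(OCC)OCC)[C@@H]2[C@](C)(CC[C@@]2(O[Si](CC)(CC)CC)C(C)C)CC1=O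
A1 | alternative 1 | ring A triene diol for ring-closing metathesis (C6 vinyl carbinol, C9 isopropenyl ketone) | C=C[C@H](O)[C@@H]1[C@](C)(CC[C@@]1(O)C(C)C)CC(=O)C(C)=C
A2 | alternative 2 | cis-fused oxa-bridged (5+2) adduct (6α,10α-epoxy, 5βH, C4 and C9 ketones) | CC1=C[C@H]3[C@H]2[C@](C)(CCC2=O)[C@H](O3)C1=O
A3 | alternative 3 | (S)-2,6-dimethyl-6-(4-methyl-3-oxopentyl)cyclohept-2-ene-1,4-dione | CC1=CC(=O)C[C@](C)(CCC(=O)C(C)C)CC1=O
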